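The runs stem from a simulated flask from invented constants; noise was put on by code.

The leftover in the north-west run at 0.333 h is 8% of the free monomer charged, and with 87% in chains, that run's ledger already holds 5.00% under neither heading, each entry carrying a scatter of 1.5 percentage points.

- north-west: free monomer 1.7 M; initiator 13 mM; radical scavenger 5.2 mM; run made earlier
- flask: free monomer 2.6 M; initiator 13 mM; radical scavenger 5.2 mM; time 30 h

north-west run (percent of the free monomer charged)

| time / h | monomer in chains / % | free monomer / % |
|---|---|---|
| 0.333 | 87 | 8 |
| 1.33 | 93 | 0 |
| 6.00 | 86 | 0 |
| 30.0 | 51 | 3 |

(scatter of a reading: 1.5 percentage points)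

* the moment within 30 h at which there is most monomer in chains
* the amount of monomer in chains, in percent of the free monomer charged, at that time



The intake entry comes first: read as a pseudo-first-order fall from the charge, that leftover gives free monomer in the north-west run a half-life of 0.0914 h. The outgo entry follows: between 1.33 h and 30.0 h monomer in chains falls from 93% to 51%, which reads as 33.1 h for the chain-loss half-life, the time in which monomer in chains falls to half after its peak.

The flask starts with the initiator and radical scavenger concentrations of the north-west run, so the reckoning here takes both half-lives over unchanged, although the flask starts with more free monomer. In this reckoning the flask's books close at the peak, where intake has shrunk to outgo, and that takes 8.50 intake half-lives, or 0.777 h. By then the reckoned chain-loss entry stands at 1.63%, and with the early gap taken over from the north-west run the reckoning leaves 93.4% in chains.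

The forecast, reasoning that “The peak comes when growth equals loss”, gives 0.9 h and 93.5%, a time later than this reckoning's.

The flask peaks at 0.832 h with 95.5%, and both forecast values lie within tolerance.

    initiator → 2 initiating radical (k = 2.00 h⁻¹)
    free monomer + initiating radical → growing radical + monomer in chains (k = 2.30 × 10⁷ L mol⁻¹ h⁻¹)
    free monomer + growing radical → monomer in chains + growing radical, rate k3*[growing radical]*[free monomer] (k = 2.90 × 10⁷ L mol⁻¹ h⁻¹)
    2 growing radical → dead chain (k = 4.00 × 10⁷ L mol⁻¹ s⁻¹)
    growing radical + radical scavenger → ended chains (k = 8.80 × 10⁵ L mol⁻¹ s⁻¹)
    monomer in chains → over-reaction product (k = 0.0220 h⁻¹)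
    free monomer ⇌ dormant form (K = 0.700, k = 0.170 h⁻¹)

In the flask, initiator has a half-life of 0.35 h by its own decay path alone, while monomer in chains has 32 h by the path to over-reaction product alone, longer by a factor of 91.4. At the best time initiator stands at 18.9% of its charge and over-reaction product at 1.33% of the free monomer charged. Counted from the peak, the chain-loss half-life of 33.1 h gives 51.8% at 30 h in this flask, which holds 51.0%. For the same flask read at 5.0 d it gives 7.86%, and that flask holds 7.04%.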